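**Retrosynthetic overview**

- Numbering: C1 quaternary ring-fusion carbon (methyl, whose face is called β), C2/C3 cyclopentane CH2, C4 carbinol carbon (isopropyl), C5 ring-fusion CH, C6 ester CH, C7=C8(Me) alkene, C9 ketone, C10 CH2. The strategy rests on the fifteen core carbons being an intact head-to-tail farnesyl chain that lacks only the C10–C1 and C4–C5 bonds, with C4 as the cationic carbon that takes up water.
- C6–O ester: Steglich coupling of O-silyl p-coumaric acid with the 4β,6α-diol enone. C6–OH: α-face γ-oxidation of the silyl dienol ether of the 7-en-9-one.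
- Enone: from dauc-8-en-4β-ol by hydroboration–oxidation at C9, oxidation, and Saegusa–Ito desaturation toward C7.
- Core: dauc-8-en-4β-ol from (2E,6E)-farnesyl diphosphate by one enzymatic cation cascade that closes the seven-membered ring (C10–C1) and the five-membered ring (C4–C5) together and hydrates C4. Farnesyl diphosphate comes from farnesol in two steps.

Key step: step 3

Remark: it is assumed that a cyclase of the required product specificity can be obtained by screening and directed evolution of daucane-forming cyclases; α/β refer to the face opposite to/of the C1 methyl group.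

**Route**

Step 1
Reactants: 1 (2E,6E)-farnesol
Product: 2 (2E,6E)-farnesyl chloride
Conditions: NCS, Me2S, CH2Cl2, −40 → 0 °C
Reagents that add atoms: N-chlorosuccinimide, O=C1CCC(=O)N1Cl
Why: Corey–Kim chlorination passes through an alkoxysulfonium salt that chloride displaces at the primary carbon, so the alkene position and the E,E geometry should be kept.

Step 2
Reactants: 2 (2E,6E)-farnesyl chloride
Product: 3 (2E,6E)-farnesyl diphosphate (handled as the tris-ammonium salt)
Conditions: (Bu4N)3HP2O7, MeCN, rt; then Dowex 50W (NH4+ form), cellulose chromatography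
Reagents that add atoms: tris(tetrabutylammonium) hydrogen diphosphate, CCCC[N+](CCCC)(CCCC)CCCC.CCCC[N+](CCCC)(CCCC)CCCC.CCCC[N+](CCCC)(CCCC)CCCC.OP(=O)([O-])OP(=O)([O-])[O-]
Why: SN2 displacement of the primary allylic chloride by the diphosphate trianion in dry MeCN is the standard access to allylic diphosphates, and cation exchange gives the water-soluble salt the enzyme accepts.

Step 3
Reactants: 3 (2E,6E)-farnesyl diphosphate
Product: 5 dauc-8-en-4β-ol, via nerolidyl diphosphate 4 (not isolated)
Conditions: recombinant evolved daucane-type sesquiterpene cyclase (ionisation-initiated class, from Escherichia coli), MgCl2, HEPES buffer pH 7.5, DTT, glycerol, 30 °C, pentane overlay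
Reagents that add atoms: water, O
Why: Proposed new method: no cyclase is known for this product, but the mechanism is that of every ionisation-initiated sesquiterpene cyclase, in which Mg2+-assisted loss of diphosphate from 3 and recapture at the tertiary carbon give nerolidyl diphosphate 4, rotation about its C8–C9 bond allows the cisoid geometry, and re-ionisation places the C10 allyl cation over the central alkene; the closest known reactions are the cyclisations of 3 by daucane-forming cyclases that release the C5 alcohol or the C11 alcohol from the same cascade. The seven-membered ring closes by 7-endo attack of C1 of the C1=C5 alkene on C10 and, in concert so that no secondary cation is left at C5, the five-membered ring closes by 5-exo attack of C4 of the terminal alkene on C5, which puts the charge on the isopropyl carbon C11. C1 and C5 are set together by anti addition across the E-configured C1=C5 alkene, which can only give the trans ring fusion (C1 methyl β, H5 α), and their absolute sense follows from the single chain fold that the pocket allows. A 1,2-hydride shift from C4 to C11 then gives the tertiary C4 cation, and C4 is set by the water molecule held on the β face, cis to the C1 methyl. The step needs control of the fold, of the number of hydride shifts (one, not the two that lead on to the C5 cation) and of the face of hydration, and nothing in the substrate secures any of these, so they must come from the active site, found by screening homologues and mutating the residues that line the C4/C5 region and place the water.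

Step 4
Reactants: 5 dauc-8-en-4β-ol
Product: 6 daucane-4β,9-diol (mixture at C8 and C9)
Conditions: BH3·THF, THF, 0 °C → rt; then NaOH, H2O2, 0 °C → rt
Reagents that add atoms: hydrogen peroxide, OO
Why: Hydroboration–oxidation adds syn and anti-Markovnikov to the trisubstituted C8=C9 alkene so that oxygen ends on C9, the tertiary C4 hydroxyl is held only as a borate that returns on work-up, and the new C8 and C9 centres (expected mainly from α-face attack, away from the C1 methyl) are both erased in steps 5 to 7.

Step 5
Reactants: 6 daucane-4β,9-diol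
Product: 7 4β-hydroxydaucan-9-one (C8 epimers)
Conditions: Dess–Martin periodinane, CH2Cl2, 0 °C → rt
Reagents that add atoms: none
Why: Dess–Martin oxidation takes the secondary C9 alcohol to the ketone under near-neutral conditions and cannot oxidise the tertiary C4 alcohol.

Step 6
Reactants: 7 4β-hydroxydaucan-9-one
Product: 8 4β,9-bis(trimethylsilyloxy)dauc-8-ene
Conditions: TMSCl, NaI, Et3N, MeCN, rt
Reagents that add atoms: chlorotrimethylsilane, C[Si](C)(C)Cl
Why: Silyl enol ether formation under equilibrating conditions (iodotrimethylsilane made in the flask, amine base) should favour the tetrasubstituted C8=C9 isomer over the C9=C10 isomer beside quaternary C1, both C8 epimers converge, and the C4 hydroxyl is silylated at the same time, which protects it through steps 7 to 9.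

Step 7
Reactants: 8 4β,9-bis(trimethylsilyloxy)dauc-8-ene
Product: 9 4β-(trimethylsilyloxy)dauc-7-en-9-one
Conditions: Pd(OAc)2 (1.1 equiv), MeCN, rt
Reagents that add atoms: none
Why: Saegusa–Ito oxidation, in which the divalent palladium enolate bound at C8 loses a β-hydrogen from ring carbon C7 to give the conjugated trisubstituted enone, while any C9=C10 enol ether cannot eliminate because C1 bears no hydrogen and only returns 7.

Step 8
Reactants: 9 4β-(trimethylsilyloxy)dauc-7-en-9-one
Product: 10 9-(tert-butyldimethylsilyloxy)-4β-(trimethylsilyloxy)dauca-6,8-diene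
Conditions: TBSOTf, Et3N, CH2Cl2, 0 °C → rt
Reagents that add atoms: tert-butyldimethylsilyl triflate, CC(C)(C)[Si](C)(C)OS(=O)(=O)C(F)(F)F
Why: Soft enolisation with silyl triflate and amine under equilibrating conditions should remove the γ-proton at C6 and give the through-conjugated 1-silyloxy-1,3-diene, as with ring-fused enones, the cross-conjugated C9=C10 isomer being disfavoured next to quaternary C1.

Step 9
Reactants: 10 9-(tert-butyldimethylsilyloxy)-4β-(trimethylsilyloxy)dauca-6,8-diene
Product: 12 4β,6α-dihydroxydauc-7-en-9-one, via 6α,7α-epoxide 11 (not isolated)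
Conditions: dimethyldioxirane (acetone solution), CH2Cl2, −78 → −30 °C; then HF·pyridine, THF, 0 °C
Reagents that add atoms: dimethyldioxirane, CC1(C)OO1
Why: Vinylogous Rubottom oxidation, in which the dioxirane should epoxidise the terminal C6=C7 bond of the dienol ether (C8 is fully substituted) from the α face, anti to the axial C1 methyl and the C4 silyloxy group, and fluoride then opens the epoxide through the enolate to the γ-hydroxy enone with the C6–O bond intact and frees the C4 hydroxyl, which sets C6.

Step 10
Reactants: 13 p-coumaric acid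
Product: 15 (E)-4-(tert-butyldimethylsilyloxy)cinnamic acid, via bis-silylated coumarate 14 (not isolated)
Conditions: TBSCl, imidazole, DMF, rt; then THF–H2O–AcOH (3:1:1), rt
Reagents that add atoms: tert-butyldimethylsilyl chloride, CC(C)(C)[Si](C)(C)Cl
Why: Silylation of both acidic groups followed by selective hydrolysis of the far more labile silyl ester leaves the phenol masked as its silyl ether, so the acid cannot acylate itself in step 11.

Step 11
Reactants: 12 4β,6α-dihydroxydauc-7-en-9-one; 15 (E)-4-(tert-butyldimethylsilyloxy)cinnamic acid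
Product: 16 6α-[(E)-4-(tert-butyldimethylsilyloxy)cinnamoyloxy]-4β-hydroxydauc-7-en-9-one
Conditions: DCC, DMAP (cat.), CH2Cl2, 0 °C → rt
Reagents that add atoms: none
Why: Steglich esterification acylates the secondary allylic C6 hydroxyl with retention, while the tertiary C4 hydroxyl flanked by the isopropyl group is too hindered to react and the conditions are too mild to isomerise the γ-hydroxy enone.

Step 12
Reactants: 16 6α-[(E)-4-(tert-butyldimethylsilyloxy)cinnamoyloxy]-4β-hydroxydauc-7-en-9-one
Product: 17 6α-[(E)-4-hydroxycinnamoyloxy]-4β-hydroxydauc-7-en-9-one (target)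
Conditions: HF·pyridine, pyridine, THF, 0 °C → rt
Reagents that add atoms: none
Why: Fluoride cleaves the aryl silyl ether under buffered, non-basic conditions that leave the cinnamate ester, the enone and the tertiary alcohol untouched.

**Compound list**

1 | (2E,6E)-farnesol | CC(C)=CCC/C(C)=C/CC/C(C)=C/CO | starting material
2 | (2E,6E)-farnesyl chloride | CC(C)=CCC/C(C)=C/CC/C(C)=C/CCl | intermediate
3 | (2E,6E)-farnesyl diphosphate (tris-ammonium salt in practice, written as the acid) | CC(C)=CCC/C(C)=C/CC/C(C)=C/COP(=O)(O)OP(=O)(O)O | intermediate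
4 | (6E)-nerolidyl diphosphate, enzyme-bound; the configuration of its tertiary carbon is fixed by the pocket and lost on re-ionisation, so it is left open | CC(C)=CCC/C(C)=C/CCC(C)(C=C)OP(=O)(O)OP(=O)(O)O | intermediate (not isolated)
5 | dauc-8-en-4β-ol (trans-fused, 1β-methyl, 5α-H, 4α-isopropyl) | CC1=CC[C@@]2(C)CC[C@@](O)(C(C)C)[C@@H]2CC1 | intermediate
6 | daucane-4β,9-diol (C8 and C9 left open, mixture) | CC1CC[C@@H]2[C@](C)(CC[C@@]2(O)C(C)C)CC1O | intermediate
7 | 4β-hydroxydaucan-9-one (C8 left open, epimers) | CC1CC[C@@H]2[C@](C)(CC[C@@]2(O)C(C)C)CC1=O | intermediate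
8 | 4β,9-bis(trimethylsilyloxy)dauc-8-ene | CC1=C(O[Si](C)(C)C)C[C@@]2(C)CC[C@@](O[Si](C)(C)C)(C(C)C)[C@@H]2CC1 | intermediate
9 | 4β-(trimethylsilyloxy)dauc-7-en-9-one | CC1=CC[C@@H]2[C@](C)(CC[C@@]2(O[Si](C)(C)C)C(C)C)CC1=O | intermediate
10 | 9-(tert-butyldimethylsilyloxy)-4β-(trimethylsilyloxy)dauca-6,8-diene | CC1=C(O[Si](C)(C)C(C)(C)C)C[C@@]2(C)CC[C@@](O[Si](C)(C)C)(C(C)C)[C@@H]2C=C1 | intermediate
11 | 6α,7α-epoxy-9-(tert-butyldimethylsilyloxy)-4β-(trimethylsilyloxy)dauc-8-ene | CC1=C(O[Si](C)(C)C(C)(C)C)C[C@@]2(C)CC[C@@](O[Si](C)(C)C)(C(C)C)[C@@H]2[C@H]3O[C@@H]13 | intermediate (not isolated)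
12 | 4β,6α-dihydroxydauc-7-en-9-one | CC1=C[C@H](O)[C@@H]2[C@](C)(CC[C@@]2(O)C(C)C)CC1=O | intermediate
13 | p-coumaric acid | OC(=O)/C=C/c1ccc(O)cc1 | starting material
14 | tert-butyldimethylsilyl (E)-4-(tert-butyldimethylsilyloxy)cinnamate | CC(C)(C)[Si](C)(C)OC(=O)/C=C/c1ccc(O[Si](C)(C)C(C)(C)C)cc1 | intermediate (not isolated)
15 | (E)-4-(tert-butyldimethylsilyloxy)cinnamic acid | OC(=O)/C=C/c1ccc(O[Si](C)(C)C(C)(C)C)cc1 | intermediate
16 | 6α-[(E)-4-(tert-butyldimethylsilyloxy)cinnamoyloxy]-4β-hydroxydauc-7-en-9-one | CC1=C[C@H](OC(=O)/C=C/c2ccc(O[Si](C)(C)C(C)(C)C)cc2)[C@@H]2[C@](C)(CC[C@@]2(O)C(C)C)CC1=O | intermediate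
17 | 6α-[(E)-4-hydroxycinnamoyloxy]-4β-hydroxydauc-7-en-9-one | CC1=C[C@H](OC(=O)/C=C/c2ccc(O)cc2)[C@@H]2[C@](C)(CC[C@@]2(O)C(C)C)CC1=O | target

**Step count**

Total: 12 steps. Longest linear sequence: 11 steps (steps 1 to 9, 11 and 12).

**Steps most likely to fail**

Step 3. The cascade may run on past the C4 cation by a second hydride shift, end by proton loss, or take up water on the wrong face. No enzyme may be found that avoids all three.
Fallback: a fully chemical build of the bicycle, in which olefin metathesis and a carbonyl addition at C4 replace the cation cascade. No known non-enzymatic reaction folds 1, 2 or 3 in this way, so this fallback cannot set out from a compound of the route. It replaces compounds 1 to 8, starts from commercial 3-ethoxycyclopent-2-en-1-one F1 and comes back to the route at 9.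
- Addition of (3-methylbut-3-en-1-yl)magnesium bromide to F1 and acid work-up (Stork–Danheiser transposition) should give 3-(3-methylbut-3-en-1-yl)cyclopent-2-en-1-one F2.
- Copper-catalysed asymmetric conjugate addition of Me3Al (Cu(OTf)2, chiral N-heterocyclic carbene or phosphoramidite ligand of the enantiomer that delivers the C1 configuration of the target), with trapping of the aluminium enolate by TMSOTf, should give the silyl enol ether 3-methyl-3-(3-methylbut-3-en-1-yl)-1-(trimethylsilyloxy)cyclopent-1-ene F3.
- MeLi frees the regiodefined lithium enolate, and allyl iodide should alkylate C5 anti to the longer chain, cis to the methyl group, to give 2-allyl-3-methyl-3-(3-methylbut-3-en-1-yl)cyclopentan-1-one F4. Its C5 epimer is removed or equilibrated.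
- Ring-closing metathesis with the second-generation Grubbs catalyst closes the seven-membered ring at C7=C8 and should give the trans-fused ketone 11,12,13-trinordauc-7-en-4-one F5.
- i-PrMgCl with CeCl3 should add to the C4 ketone from the α face, away from C6 and the C1 methyl, to give dauc-7-en-4β-ol F6.
- SeO2 with t-BuOOH oxidises the ring methylene next to the more substituted alkene carbon to give dauc-7-ene-4β,9-diol F7.
- Dess–Martin oxidation gives 4β-hydroxydauc-7-en-9-one F8, and 1-(trimethylsilyl)imidazole silylates the tertiary alcohol to give 9.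

Step 9. The oxidant may add to the β face of C6, or to the enol ether carbon C8 in place of the diene terminus.
Fallback: correct C6 by inversion during the esterification. It sets out from 10 and comes back at 16. If attack is mainly on the β face, step 9 delivers the 6β,7β-epoxide F12 and, after HF·pyridine, 4β,6β-dihydroxydauc-7-en-9-one F13. Mitsunobu esterification of F13 with acid 15 (PPh3, DIAD, toluene, 0 °C → rt) inverts the secondary allylic centre and gives 16 directly, the tertiary C4 hydroxyl being inert.

Step 8. Proton loss from C10 in place of C6 would give the cross-conjugated dienol ether, and step 9 would then oxidise C10.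
Fallback: reach C6 through the equilibrated potassium dienolate and a β,γ-epoxide, with no silyl dienol ether. It sets out from 9 and comes back at 12.
- KOt-Bu in t-BuOH/THF equilibrates the enolates of 9 to the through-conjugated dienolate. Quenching into cold aqueous AcOH protonates C8 kinetically and should give the deconjugated ketone 4β-(trimethylsilyloxy)dauc-6-en-9-one F9.
- mCPBA (NaHCO3, CH2Cl2, 0 °C) epoxidises the isolated C6=C7 alkene from the α face to give 6α,7α-epoxy-4β-(trimethylsilyloxy)daucan-9-one F10.
- Et3N opens the β,γ-epoxy ketone by β-elimination to 6α-hydroxy-4β-(trimethylsilyloxy)dauc-7-en-9-one F11, and HF·pyridine removes the silyl group to give 12.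

**Further compounds**

F1 | step 3 | 3-ethoxycyclopent-2-en-1-one | CCOC1=CC(=O)CC1
F2 | step 3 | 3-(3-methylbut-3-en-1-yl)cyclopent-2-en-1-one | CC(=C)CCC1=CC(=O)CC1
F3 | step 3 | 3-methyl-3-(3-methylbut-3-en-1-yl)-1-(trimethylsilyloxy)cyclopent-1-ene (quaternary carbon as C1 of the target) | C[Si](C)(C)OC1=C[C@](C)(CC1)CCC(C)=C
F4 | step 3 | 2-allyl-3-methyl-3-(3-methylbut-3-en-1-yl)cyclopentan-1-one (allyl cis to methyl) | C=CC[C@@H]1[C@](C)(CCC1=O)CCC(C)=C
F5 | step 3 | 11,12,13-trinordauc-7-en-4-one (trans-fused) | CC1=CC[C@@H]2[C@](C)(CCC2=O)CC1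
F6 | step 3 | dauc-7-en-4β-ol | CC1=CC[C@@H]2[C@](C)(CC[C@@]2(O)C(C)C)CC1
F7 | step 3 | dauc-7-ene-4β,9-diol (C9 left open) | CC1=CC[C@@H]2[C@](C)(CC[C@@]2(O)C(C)C)CC1O
F8 | step 3 | 4β-hydroxydauc-7-en-9-one | CC1=CC[C@@H]2[C@](C)(CC[C@@]2(O)C(C)C)CC1=O
F9 | step 8 | 4β-(trimethylsilyloxy)dauc-6-en-9-one (C8 left open) | CC1C=C[C@@H]2[C@](C)(CC[C@@]2(O[Si](C)(C)C)C(C)C)CC1=O
F10 | step 8 | 6α,7α-epoxy-4β-(trimethylsilyloxy)daucan-9-one (C8 left open) | CC1[C@@H]3O[C@@H]3[C@@H]2[C@](C)(CC[C@@]2(O[Si](C)(C)C)C(C)C)CC1=O
F11 | step 8 | 6α-hydroxy-4β-(trimethylsilyloxy)dauc-7-en-9-one | CC1=C[C@H](O)[C@@H]2[C@](C)(CC[C@@]2(O[Si](C)(C)C)C(C)C)CC1=O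
F12 | step 9 | 6β,7β-epoxy-9-(tert-butyldimethylsilyloxy)-4β-(trimethylsilyloxy)dauc-8-ene | CC1=C(O[Si](C)(C)C(C)(C)C)C[C@@]2(C)CC[C@@](O[Si](C)(C)C)(C(C)C)[C@@H]2[C@@H]3O[C@H]13
F13 | step 9 | 4β,6β-dihydroxydauc-7-en-9-one | CC1=C[C@@H](O)[C@@H]2[C@](C)(CC[C@@]2(O)C(C)C)CC1=O
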